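The single-handed catalyst met a racemate, so I reckoned this flask from the symmetric case as the zero of the scale.

| setting | east | south | south-east | flask |
|---|---|---|---|---|
| left-handed substrate | 0.056 M | 0.088 M | 0.040 M | 0.040 M |
| right-handed substrate | 0.056 M | 0.088 M | 0.040 M | 0.040 M |
| solid reagent | 2 equiv | 2 equiv | 2 equiv | 2.00 equiv |
| catalyst | 2.5 mol% | 2.5 mol% | 1.2 mol% | 2.5 mol% |
| remark | run made earlier | run made earlier | run made earlier |  |
| time |  |  |  | 4.0 h |

| run | time / h | left-handed product / % | right-handed product / % |
|---|---|---|---|
| east | 0.250 | 2.2 | 0 |
| east | 0.833 | 8.5 | 1.0 |
| east | 1.33 | 15.3 | 0.5 |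
| east | 2.50 | 24.9 | 1.6 |
| east | 3.00 | 27.0 | 0 |
| south | 0.250 | 2.7 | 0.6 |
| south | 0.500 | 4.8 | 0 |
| south | 0.833 | 10.6 | 0 |
| south | 1.50 | 15.1 | 0.7 |
| south | 3.00 | 31.8 | 0.7 |
| south-east | 0.250 | 1.7 | 0 |
| south-east | 0.833 | 6.1 | 1.1 |
| south-east | 1.33 | 6.7 | 0 |
| south-east | 2.50 | 13.6 | 0.1 |
| south-east | 3.00 | 16.6 | 0 |

(standard deviation of a reading: 1 percentage point)

- catalyst is single-handed; left-handed substrate and right-handed substrate are mirror images of each other, charged as a racemate, each of them at the stated concentration
- given per volume of solution although it is solid: solid reagent
- what was read earlier has a scatter of 1 percentage point, one standard deviation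
- at the start none of the solid reagent is in solution
- an excess is the difference of the two amounts in percent of their sum
- an excess is below zero if the other one leads

* excess of left-handed product over right-handed product in the product at 12 min
* excess of left-handed product over right-handed product in the product at 4.0 h
* part of the left-handed substrate and right-handed substrate charged together that has reacted at 4.0 h

With the main step alone, and no preference between the mirror images, I took the two products as forming alike, which put the excess at zero. Next I added the catalyst's preference, summing each product over the readings of the east, south and south-east runs: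

left-handed product: 187.6%

right-handed product: 6.30%

selectivity factor: 29.8, the left-handed product formed per right-handed product

excess = (factor minus one)/(factor plus one) = 93.5%

This was a rough reading: the right-handed readings stood at the level of the scatter, 1 percentage point. Then I added the draining of the left-handed substrate. In the south run the left-handed product reached 31.8% against the 50.0% charged as left-handed, yet it gained 0.111 h⁻¹ of the charge over the last stretch, against 0.101 h⁻¹ up to 1.50 h. I saw no sag in the south run, and on that reading I kept the factor flat. For the rest I assumed that catalyst, solid reagent and time act alike on both products and drop out of the factor, so I committed to 93.5% at both asked times; the factor gave me no conversion.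

The forecast said an excess of 98% at 12 min and 97% at 4.0 h, with 38% reacted, holding of the average of the right-handed readings that it “is what clipped noise around zero gives, so selectivity is very high”. I had taken those readings at face value, so my excess was lower than the forecast's.

The flask gave 95.1% at 12 min, 95.1% at 4.0 h, and 30.5% reacted.

    partner + catalyst + left-handed substrate → catalyst + left-handed product (k = 15.6 M⁻² s⁻¹)
    partner + catalyst + right-handed substrate → catalyst + right-handed product (k = 0.388 M⁻² s⁻¹)
    left-handed substrate ⇌ right-handed substrate (k = 0.0172 s⁻¹)
    partner → decomposition product (k = 3.23 × 10⁻⁷ s⁻¹)
    partner → decomposed reagent (k = 0.00122 s⁻¹)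
    solid reagent ⇌ partner, rate k6*(cs6 - [partner]) while solid is left; crystals form when [partner] > cs6 (solubility = 15.0 mM, k = 5.85 × 10⁻⁴ s⁻¹)

The excess stood level between both times, 1.6 points above mine, while the reacted part fell 7.5 points short of the forecast, with the solid reagent at 0% of its charge and 0.0555 M of decomposed reagent in the flask at 4.00 h. In the neighbouring flask with 10 mol% of catalyst, my factor turned its 56.8% of left-handed product into 1.91% of right-handed product and an excess of 93.5%. That flask held 1.42% of right-handed product at 4.00 h, showed an excess of 95.1%, and had 58.2% reacted, its left-handed product standing above the 50.0% charged as left-handed.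

(All runs are simulated on assumed constants; scatter was added.)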